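## The problem

The target is galangin (3,5,7-trihydroxyflavone) joined through C8 of ring A to C5' of a 1,7-diarylheptan-3-one. The two halves share one C(sp2)–C(sp3) bond, and the only stereocentre, C5' (R), sits at that junction, benzylic to ring A and β to the C3' ketone.

In a preformed 5,7-dioxygenated flavonol, C6 and C8 are almost equally nucleophilic. The C8–C5' bond, with its configuration, must therefore exist before ring C is built, and ring C must then close without a choice between two ring-A carbons.

No second stereocentre is available to relay from, so C5' must be set by a catalyst or reagent. Once set it is not acidic, but it is attached to a very electron-rich arene that will not tolerate strong acid.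

The free flavonol is air- and base-sensitive. The C3' ketone lies 1,5 to a ring-A oxygen on either side of C8, so a free ortho hydroxyl can close onto it as a hemiketal and lose water under acid. The four hydroxyls are therefore best carried as one kind of ether that is removed last under neutral conditions. The ketone is enolisable on both sides and has to pass through base, Lewis acid and hydrogen.

The feature that makes the key step possible is C4a. In a ring A already bearing O1, the C8 chain and the two ether oxygens, C4a is the only unsubstituted carbon ortho to O1. It is ortho to O5 and para to O7, and an acyl carbon C4 held on O1 through C2=C3 can reach it, and no other carbon, in a six-membered transition state.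

## Retrosynthesis

**22 to 21.** The four O–benzyl bonds of the target 22 are cut last, leading back to the tetra-O-benzyl ether 21. One protecting group for all four hydroxyls allows a single neutral hydrogenolysis, so the free 7-hydroxyl never meets acid next to the C3' ketone. The ketone is carried unprotected. A dioxolane would have to be installed on a keto-phenol prone to ring–chain tautomerism, would cost two steps, and would be the group most exposed to acid chloride, Lewis acid and HCl in the ring closure. The forward step must cleave benzyl ethers without reducing the C2=C3 bond or the ketone.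

**21 to 19.** Ring C is opened at C4–C4a, giving the 3-aryloxy-2-benzyloxy-3-phenylacrylic acid 19, which closes through its acid chloride 20. The neighbouring cuts at O1–C2 (diketone cyclodehydration or oxidative chalcone closure) need an acyl group on ring A first. On phenol 11 both free ring carbons are doubly oxygen-activated, and 6'-oxygenated chalcones tend to give aurones. With the acyl carbon tethered through O1, only C4a is within reach. The precursor lacks ring C and is an open aryl vinyl ether. The forward reaction needs the carboxyl carbon cis to the aryloxy group (or able to become so), activation mild enough for four benzyl ethers, and intramolecular delivery.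

**19 to 11 and 17.** The O1–C2 bond is cut through ester 18, giving phenol 11 and the enol triflate 17. C2 is treated as the β-carbon of an acrylate bearing a leaving group. Conjugate addition of the phenol to an alkynoate would form the same bond but would leave C3 as C–H and add an oxidation later. Triflate 17 brings the C3 oxygen in as its benzyl ether. It comes from β-keto ester 15, the C-acylation product of ester 12 with acid chloride 13. The forward step needs a hindered phenoxide to attack a fully substituted β-carbon, and the later ester hydrolysis must leave the enol ether intact.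

**11 to 7.** The ketone is cut at C3'–C2', giving Weinreb amide 8 and Grignard reagent 10 (from bromide 9). Amide 8 is the ring-opened form of lactone 7. The lactone holds O1 and the C3' acyl carbon in one functional group, so its opening releases the phenol and the acyl donor together. Direct Grignard addition to 7 would over-add, because the aryloxide leaves at once. The forward steps must stop at the ketone and keep the stereocentre, which is β to the carbonyl.

**7 to 2 and 6.** The C5'–C6' bond is cut, giving coumarin 2 and Grignard reagent 6. The other cut at the stereocentre, C5'–C8, would need a 2,6-dioxygenated aryl metal to add to an enone, and such reagents transmetalate slowly and protodemetalate easily. Adding the alkyl group to an acceptor that already carries the aryl ring avoids this. Coumarin 2 is the dibenzyl ether of 1. Reagent 6 comes from bromide 5, made from alcohol 4 and homovanillyl alcohol 3. The forward step must control the face of C4 on an electron-rich, peri-substituted coumarin.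

## Roads not taken

**Alternative 1:** The cut is at C5'–C6' and C5'–C4', with the salicylaldehyde carbon becoming C5'. In the forward step Grignard reagent 6 adds to the O-Boc salicylaldehyde A1. The carbonate migrates to the new alkoxide and leaves, giving an ortho-quinone methide. The chiral enol ether A2 (the enantiomer giving the R centre at C5') traps it in an inverse-demand hetero-Diels–Alder reaction to give chroman ketal A3.

- Merits: three components combine in one flask, two skeletal bonds and the stereocentre form together, and hydrolysis of A3 would deliver keto-phenol 11. This is more convergent than steps 4 to 6 of the chosen route and avoids conjugate addition to a deactivated coumarin.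
- Weak points: such cycloadditions are established mainly for monosubstituted vinyl ethers. A2 is 1,1-disubstituted, so the facial bias of the trans-2-phenylcyclohexyl group and the endo preference are less secure. A2 must be made by ester methylenation, and the auxiliary is stoichiometric and lost on hydrolysis.
- Comparison: this road does not address ring C, so it competes with the route to 11, not with the key step. The chosen plan offers catalytic control of the stereocentre on the acceptor class for which it is known, and lactone 7, which releases O1 and the acyl donor in one opening.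

**Alternative 2:** The cut is at C4'–C3' and C3'–C2'. The primary iodide A4, carbon monoxide A5 and the borane A6 are joined by a zerovalent palladium catalyst such as Pd(PPh3)4 in a carbonylative alkyl–alkyl Suzuki–Miyaura coupling. The product A7 is identical with 21.

- Merits: the ketone appears one step before the end, so no intermediate carries an enolisable ketone through base or Lewis acid. The chosen route carries it unprotected through five steps, so this road is better on that point.
- Weak points: A4 is a β-branched, β-aryl primary iodide. The alkylpalladium species can undergo β-hydride elimination, and the radical character of the light-assisted variant invites 1,2-aryl shift and addition to the chromone. A4 still needs ring C built by some other method, and its C4' handle has to be carried in masked form and then converted to the iodide, which adds steps.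
- Comparison: the chosen plan makes the ketone in two reliable steps from lactone 7 and accepts the burden of carrying it.

**Alternative 3:** The cut is at C8a–O1, C4a–C4 and O1–C2. Fluoride generates the C4a–C8a aryne from the ortho-silylaryl triflate A8. The carboxylate of 3-phenylpropiolic acid A9 adds through oxygen at C8a, the aryl anion at C4a takes the acyl group, and the phenoxide closes onto the ynone to give flavone A10.

- Merits: three bonds form in one operation from a commercial acid. The regiochemistry is plausible, since the C5 oxygen directs the nucleophile to the remote aryne carbon.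
- Weak points: A8 is a fully substituted benzene with adjacent silyl and triflyloxy groups beside the hindered chain. Making it needs ortho-functionalisation of a phenol whose para position is also open. A10 lacks the C3 oxygen and needs a ketal, so oxidation at C3 and deprotection are added.
- Comparison: this road has better bond economy in its key step. The chosen plan uses the C4a–H bond of the same phenol directly and brings the C3 oxygen in with the acrylate.

Key step: step 11

Assumption 1: the antipode of the ferrocenyl diphosphine in step 4 is the one that delivers the alkyl group to the face of C4 giving (R)-7; the mirror-image ligand is used if a trial on 2 shows the opposite sense.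

Assumption 2: 17, 18 and 19 may form as mixtures of double-bond isomers; they are drawn with the carbonyl carbon cis to the triflyloxy or aryloxy group and carried on as formed, because step 11 equilibrates them.

## Route

Step 1
Reactants: 1 coumarin-5,7-diol (5,7-dihydroxy-2H-chromen-2-one)
Product: 2 dibenzyl ether 5,7-bis(benzyloxy)-2H-chromen-2-one
Conditions: BnBr, K2CO3, DMF, 60 °C
Reagents that add atoms: benzyl bromide, BrCc1ccccc1
Why: Williamson ether synthesis; neither phenol is chelated to the remote lactone carbonyl, so both should alkylate readily.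

Step 2
Reactants: 3 homovanillyl alcohol (4-hydroxy-3-methoxyphenethyl alcohol)
Product: 4 benzyl ether 2-[4-(benzyloxy)-3-methoxyphenyl]ethanol
Conditions: BnBr, K2CO3, acetone, reflux
Reagents that add atoms: benzyl bromide, BrCc1ccccc1
Why: Williamson ether synthesis; carbonate deprotonates only the phenol, so the primary alcohol should stay free.

Step 3
Reactants: 4 benzyl ether 2-[4-(benzyloxy)-3-methoxyphenyl]ethanol
Product: 5 bromide 2-[4-(benzyloxy)-3-methoxyphenyl]ethyl bromide
Conditions: CBr4, PPh3, CH2Cl2, 0 °C
Reagents that add atoms: carbon tetrabromide, BrC(Br)(Br)Br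
Why: Appel reaction of a primary alcohol under neutral conditions that spare the benzyl ether.

Step 4
Reactants: 5 bromide 2-[4-(benzyloxy)-3-methoxyphenyl]ethyl bromide; 2 dibenzyl ether 5,7-bis(benzyloxy)-2H-chromen-2-one
Product: 7 lactone (4R)-5,7-bis(benzyloxy)-4-{2-[4-(benzyloxy)-3-methoxyphenyl]ethyl}chroman-2-one, via arylethylmagnesium bromide 6 (not isolated)
Conditions: Mg, Et2O, rt; then 2, CuBr·SMe2 (5 mol %), (R)-1-[(SP)-2-(dicyclohexylphosphino)ferrocenyl]ethyldiphenylphosphine or its mirror image (6 mol %), CH2Cl2, −72 °C; aq. NH4Cl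
Reagents that add atoms: none
Why: Copper-catalysed asymmetric conjugate addition of a Grignard reagent to a coumarin; the chiral monovalent-copper diphosphine complex delivers the alkyl group to one face of C4 (catalyst control), which sets the future C5' as R, and protonation of the magnesium enolate creates no further centre.

Step 5
Reactants: 7 lactone (4R)-5,7-bis(benzyloxy)-4-{2-[4-(benzyloxy)-3-methoxyphenyl]ethyl}chroman-2-one
Product: 8 Weinreb amide (3R)-3-[2,4-bis(benzyloxy)-6-hydroxyphenyl]-5-[4-(benzyloxy)-3-methoxyphenyl]-N-methoxy-N-methylpentanamide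
Conditions: MeNH(OMe)·HCl, iPrMgCl, THF, −20 → 0 °C; aq. NH4Cl
Reagents that add atoms: N,O-dimethylhydroxylamine hydrochloride, CNOC.Cl
Why: Aminolysis of an aryl ester (lactone) by the chloromagnesium amide of the Weinreb amine; the opening frees the phenol oxygen that becomes O1, and the stereocentre β to the carbonyl is not touched.

Step 6
Reactants: 8 Weinreb amide (3R)-3-[2,4-bis(benzyloxy)-6-hydroxyphenyl]-5-[4-(benzyloxy)-3-methoxyphenyl]-N-methoxy-N-methylpentanamide; 9 (2-bromoethyl)benzene
Product: 11 keto-phenol (5R)-5-[2,4-bis(benzyloxy)-6-hydroxyphenyl]-7-[4-(benzyloxy)-3-methoxyphenyl]-1-phenylheptan-3-one, via phenethylmagnesium bromide 10 (not isolated)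
Conditions: Mg, THF, rt; then 8, THF, −20 → 0 °C (3 equiv of 10); aq. NH4Cl
Reagents that add atoms: none
Why: Weinreb ketone synthesis; one equivalent of 10 deprotonates the phenol, the chelated tetrahedral adduct blocks over-addition, and 11 (which may sit partly as its ring-closed hemiketal) is kept away from acid and used directly.

Step 7
Reactants: 12 methyl 2-(benzyloxy)acetate; 13 benzoyl chloride
Product: 15 keto ester methyl 2-(benzyloxy)-3-oxo-3-phenylpropanoate, via lithium ester enolate 14 (not isolated)
Conditions: LiN(SiMe3)2 (2.2 equiv), THF, −78 °C; then 13, −78 → 0 °C; aq. NH4Cl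
Reagents that add atoms: none
Why: Claisen-type C-acylation of an ester enolate with an acid chloride; the second equivalent of base converts the product to its enolate and so prevents a second acylation.

Step 8
Reactants: 15 keto ester methyl 2-(benzyloxy)-3-oxo-3-phenylpropanoate
Product: 17 enol triflate methyl (E)-2-(benzyloxy)-3-phenyl-3-(trifluoromethylsulfonyloxy)prop-2-enoate, via sodium enolate 16 (not isolated)
Conditions: NaH, THF, 0 °C; then PhNTf2, 0 °C → rt; aq. NH4Cl
Reagents that add atoms: N-phenylbis(trifluoromethanesulfonimide), O=S(=O)(N(c1ccccc1)S(=O)(=O)C(F)(F)F)C(F)(F)F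
Why: O-sulfonylation of a β-keto ester enolate; the sodium chelate between the two carbonyl oxygens should place the triflyloxy group cis to the ester.

Step 9
Reactants: 11 keto-phenol (5R)-5-[2,4-bis(benzyloxy)-6-hydroxyphenyl]-7-[4-(benzyloxy)-3-methoxyphenyl]-1-phenylheptan-3-one; 17 enol triflate methyl (E)-2-(benzyloxy)-3-phenyl-3-(trifluoromethylsulfonyloxy)prop-2-enoate
Product: 18 ester methyl (E)-2-(benzyloxy)-3-{3,5-bis(benzyloxy)-2-[(3R)-1-[4-(benzyloxy)-3-methoxyphenyl]-5-oxo-7-phenylheptan-3-yl]phenoxy}-3-phenylprop-2-enoate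
Conditions: Cs2CO3, DMF, 0 °C → rt
Reagents that add atoms: none
Why: Nucleophilic vinylic substitution (addition–elimination) of a phenoxide at the β-carbon of a β-sulfonyloxy acrylate forms the O1–C2 bond; carbonate ionises the phenol but not the ketone, and the ester-stabilised carbanion should expel triflate with largely retained geometry.

Step 10
Reactants: 18 ester methyl (E)-2-(benzyloxy)-3-{3,5-bis(benzyloxy)-2-[(3R)-1-[4-(benzyloxy)-3-methoxyphenyl]-5-oxo-7-phenylheptan-3-yl]phenoxy}-3-phenylprop-2-enoate
Product: 19 acid (E)-2-(benzyloxy)-3-{3,5-bis(benzyloxy)-2-[(3R)-1-[4-(benzyloxy)-3-methoxyphenyl]-5-oxo-7-phenylheptan-3-yl]phenoxy}-3-phenylprop-2-enoic acid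
Conditions: LiOH·H2O, THF/MeOH/H2O, 40 °C; then 1 M HCl, 0 °C, to pH 3
Reagents that add atoms: lithium hydroxide, [Li+].[OH-]
Why: Ester saponification; β-aryloxyacrylate esters are hydrolysed to their acids without loss of the aryloxy group in the classical chromone syntheses, and the ketone has no epimerisable α-centre.

Step 11
Reactants: 19 acid (E)-2-(benzyloxy)-3-{3,5-bis(benzyloxy)-2-[(3R)-1-[4-(benzyloxy)-3-methoxyphenyl]-5-oxo-7-phenylheptan-3-yl]phenoxy}-3-phenylprop-2-enoic acid
Product: 21 flavone 3,5,7-tris(benzyloxy)-8-[(3R)-1-[4-(benzyloxy)-3-methoxyphenyl]-5-oxo-7-phenylheptan-3-yl]-2-phenyl-4H-chromen-4-one, via acid chloride 20 (not isolated)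
Conditions: 1-chloro-N,N,2-trimethylpropenylamine (1.2 equiv), CH2Cl2, 0 °C → rt; then dilution to 5 mM, ZnCl2 (1 M in Et2O, 1.5 equiv), 0 °C → rt
Reagents that add atoms: none
Why: The α-chloroenamine turns the acid into acid chloride 20 under neutral conditions, and ZnCl2 polarises the C–Cl bond to an acylium-like species that the O1 lone pair stabilises as a ketene–oxocarbenium form. That form lowers the barrier to rotation about C2–C3, so either double-bond isomer can reach the geometry with the acyl carbon cis to the aryloxy group. C4a then attacks the acyl carbon in an intramolecular Friedel–Crafts acylation and loss of the proton restores ring A; the closest known reaction is the Ruhemann-type closure of β-aryloxycinnamic and β-aryloxyacrylic acids to flavones and chromones. Ring C closes in a six-membered exo-trig mode at the acyl carbon, forming the C4–C4a bond. No stereocentre is formed and C5', which has no leaving group and no acidic hydrogen, is not at risk. Site selectivity comes from the tether, since C6 is equally activated but can be reached only by another molecule, which dilution suppresses. Closure onto the C2 phenyl ring (five-membered) or onto the benzyl ring of the C3 ether (six-membered) would use unactivated arenes and should not compete with a phloroglucinol triether. ZnCl2 is too weak to cleave the benzyl ethers in general, and chelation-assisted loss of the 5-O-benzyl group after closure would be harmless because all benzyl groups fall in the next step.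

Step 12
Reactants: 21 flavone 3,5,7-tris(benzyloxy)-8-[(3R)-1-[4-(benzyloxy)-3-methoxyphenyl]-5-oxo-7-phenylheptan-3-yl]-2-phenyl-4H-chromen-4-one
Product: 22 target 3,5,7-trihydroxy-8-[(3R)-1-(4-hydroxy-3-methoxyphenyl)-5-oxo-7-phenylheptan-3-yl]-2-phenyl-4H-chromen-4-one
Conditions: H2 (1 atm), Pd/C (10 %), THF/MeOH, rt
Reagents that add atoms: none
Why: Hydrogenolysis of four benzyl ethers under neutral conditions; the dialkyl ketone and the chromone C2=C3 bond are normally untouched at one atmosphere, and the absence of acid keeps the 7-hydroxyl from closing onto the C3' ketone.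

## Compound list

1 | 5,7-dihydroxy-2H-chromen-2-one | O=c1ccc2c(O)cc(O)cc2o1 | starting material
2 | 5,7-bis(benzyloxy)-2H-chromen-2-one | O=c1ccc2c(OCc3ccccc3)cc(OCc3ccccc3)cc2o1 | intermediate
3 | 4-hydroxy-3-methoxyphenethyl alcohol | COc1cc(CCO)ccc1O | starting material
4 | 2-[4-(benzyloxy)-3-methoxyphenyl]ethanol | COc1cc(CCO)ccc1OCc1ccccc1 | intermediate
5 | 2-[4-(benzyloxy)-3-methoxyphenyl]ethyl bromide | COc1cc(CCBr)ccc1OCc1ccccc1 | intermediate
6 | {2-[4-(benzyloxy)-3-methoxyphenyl]ethyl}magnesium bromide | COc1cc(CC[Mg]Br)ccc1OCc1ccccc1 | intermediate (not isolated)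
7 | (4R)-5,7-bis(benzyloxy)-4-{2-[4-(benzyloxy)-3-methoxyphenyl]ethyl}chroman-2-one | O=C1C[C@@H](CCc2ccc(OCc3ccccc3)c(OC)c2)c2c(OCc3ccccc3)cc(OCc3ccccc3)cc2O1 | intermediate
8 | (3R)-3-[2,4-bis(benzyloxy)-6-hydroxyphenyl]-5-[4-(benzyloxy)-3-methoxyphenyl]-N-methoxy-N-methylpentanamide | COc1cc(CC[C@H](CC(=O)N(C)OC)c2c(O)cc(OCc3ccccc3)cc2OCc2ccccc2)ccc1OCc1ccccc1 | intermediate
9 | (2-bromoethyl)benzene | BrCCc1ccccc1 | starting material
10 | (2-phenylethyl)magnesium bromide | Br[Mg]CCc1ccccc1 | intermediate (not isolated)
11 | (5R)-5-[2,4-bis(benzyloxy)-6-hydroxyphenyl]-7-[4-(benzyloxy)-3-methoxyphenyl]-1-phenylheptan-3-one | COc1cc(CC[C@H](CC(=O)CCc2ccccc2)c2c(O)cc(OCc3ccccc3)cc2OCc2ccccc2)ccc1OCc1ccccc1 | intermediate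
12 | methyl 2-(benzyloxy)acetate | COC(=O)COCc1ccccc1 | starting material
13 | benzoyl chloride | O=C(Cl)c1ccccc1 | starting material
14 | lithium 2-(benzyloxy)-1-methoxyethen-1-olate | [Li+].[O-]C(OC)=COCc1ccccc1 | intermediate (not isolated)
15 | methyl 2-(benzyloxy)-3-oxo-3-phenylpropanoate | COC(=O)C(OCc1ccccc1)C(=O)c1ccccc1 | intermediate
16 | sodium (E)-2-(benzyloxy)-3-methoxy-3-oxo-1-phenylprop-1-en-1-olate | COC(=O)/C(OCc1ccccc1)=C(\[O-])c1ccccc1.[Na+] | intermediate (not isolated)
17 | methyl (E)-2-(benzyloxy)-3-phenyl-3-(trifluoromethylsulfonyloxy)prop-2-enoate | COC(=O)/C(OCc1ccccc1)=C(\OS(=O)(=O)C(F)(F)F)c1ccccc1 | intermediate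
18 | methyl (E)-2-(benzyloxy)-3-{3,5-bis(benzyloxy)-2-[(3R)-1-[4-(benzyloxy)-3-methoxyphenyl]-5-oxo-7-phenylheptan-3-yl]phenoxy}-3-phenylprop-2-enoate | COC(=O)/C(OCc1ccccc1)=C(\Oc1cc(OCc2ccccc2)cc(OCc2ccccc2)c1[C@@H](CC(=O)CCc1ccccc1)CCc1ccc(OCc2ccccc2)c(OC)c1)c1ccccc1 | intermediate
19 | (E)-2-(benzyloxy)-3-{3,5-bis(benzyloxy)-2-[(3R)-1-[4-(benzyloxy)-3-methoxyphenyl]-5-oxo-7-phenylheptan-3-yl]phenoxy}-3-phenylprop-2-enoic acid | OC(=O)/C(OCc1ccccc1)=C(\Oc1cc(OCc2ccccc2)cc(OCc2ccccc2)c1[C@@H](CC(=O)CCc1ccccc1)CCc1ccc(OCc2ccccc2)c(OC)c1)c1ccccc1 | intermediate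
20 | (E)-2-(benzyloxy)-3-{3,5-bis(benzyloxy)-2-[(3R)-1-[4-(benzyloxy)-3-methoxyphenyl]-5-oxo-7-phenylheptan-3-yl]phenoxy}-3-phenylprop-2-enoyl chloride | ClC(=O)/C(OCc1ccccc1)=C(\Oc1cc(OCc2ccccc2)cc(OCc2ccccc2)c1[C@@H](CC(=O)CCc1ccccc1)CCc1ccc(OCc2ccccc2)c(OC)c1)c1ccccc1 | intermediate (not isolated)
21 | 3,5,7-tris(benzyloxy)-8-[(3R)-1-[4-(benzyloxy)-3-methoxyphenyl]-5-oxo-7-phenylheptan-3-yl]-2-phenyl-4H-chromen-4-one | COc1cc(CC[C@H](CC(=O)CCc2ccccc2)c2c(OCc3ccccc3)cc(OCc3ccccc3)c3c(=O)c(OCc4ccccc4)c(-c4ccccc4)oc23)ccc1OCc1ccccc1 | intermediate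
22 | 3,5,7-trihydroxy-8-[(3R)-1-(4-hydroxy-3-methoxyphenyl)-5-oxo-7-phenylheptan-3-yl]-2-phenyl-4H-chromen-4-one | COc1cc(CC[C@H](CC(=O)CCc2ccccc2)c2c(O)cc(O)c3c(=O)c(O)c(-c4ccccc4)oc23)ccc1O | target

## Step count and least certain steps

Total step count: 12. Longest linear sequence: 9 steps (steps 2, 3, 4, 5, 6, 9, 10, 11, 12).

**Step 11 (key step).** The most likely failure is ionisation at the C3 oxygen. The activated acyl species carries an enol benzyl ether on its α-carbon and may lose the benzyl group before the rather weakly electrophilic, oxygen-stabilised acyl carbon is attacked by C4a. Intermolecular acylation at C6 could also compete if closure is slow.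

The fallback leaves the C3 oxygen out of the acylation substrate and adds it after ring closure. It sets out from 11 and returns at 22:
- Conjugate addition of 11 to commercial ethyl 3-phenylpropiolate (K2CO3, DMF, 80 °C) should give ethyl (Z)-3-aryloxy-3-phenylprop-2-enoate F1.
- Saponification gives the acid F2.
- The acid chloride F3, formed and closed under the conditions of step 11, gives the 3-unsubstituted flavone F4, which is the classical substrate type for this closure.
- Dimethyldioxirane in acetone/CH2Cl2 at 0 °C converts F4 to the 2,3-epoxide F5.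
- A trace of TsOH opens F5 to the 3-hydroxyflavone F6.
- Hydrogenolysis as in step 12 gives 22.

**Step 4.** Conjugate addition may be slow and poorly face-selective. Two alkoxy groups feed electron density into the lactone enoate and the C5 benzyloxy group flanks C4, so uncatalysed addition or attack at the lactone carbonyl could compete.

The fallback replaces the coumarin acceptor by an iminium ion. It sets out from 6 and returns at 7:
- Quenching 6 with DMF gives 3-[4-(benzyloxy)-3-methoxyphenyl]propanal F7.
- Wittig reaction with Ph3P=CHCHO gives (E)-5-[4-(benzyloxy)-3-methoxyphenyl]pent-2-enal F8.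
- Friedel–Crafts alkylation of commercial 3,5-bis(benzyloxy)phenol with F8, catalysed by the appropriate enantiomer of 2-[diphenyl(trimethylsilyloxy)methyl]pyrrolidine, followed by hemiacetal closure, gives the lactol (4R)-5,7-bis(benzyloxy)-4-{2-[4-(benzyloxy)-3-methoxyphenyl]ethyl}chroman-2-ol F9.
- Oxidation of F9 with Ag2CO3 on Celite in refluxing toluene gives 7.

**Step 6.** The keto-phenol may close to its hemiketal and lose water to a 4H-chromene on work-up or chromatography, and the magnesium phenoxide may slow the addition.

The fallback caps the phenol before the ketone exists. It sets out from 8 and returns at 18: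
- Substitution of 8 on 17 under the conditions of step 9 gives the Weinreb amide ester methyl (E)-2-(benzyloxy)-3-{3,5-bis(benzyloxy)-2-[(3R)-1-[4-(benzyloxy)-3-methoxyphenyl]-5-[methoxy(methyl)amino]-5-oxopentan-3-yl]phenoxy}-3-phenylprop-2-enoate F10.
- Addition of 10 (1.2 equiv, THF, −40 °C) should occur at the amide in preference to the deactivated, fully substituted acrylate ester and give 18.

**Step 9.** The hindered phenoxide may attack sulfur (triflyl transfer) instead of the β-carbon, which is fully substituted and made less electrophilic by the α-benzyloxy group.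

The fallback forms the O1–C2 bond by carbenoid O–H insertion. It sets out from 11 and returns at 18:
- Diazo transfer to commercial methyl phenylpyruvate gives methyl 3-diazo-2-oxo-3-phenylpropanoate F11.
- Rh2(OAc)4-catalysed O–H insertion of F11 into 11 gives the α-aryloxy keto ester methyl 3-aryloxy-2-oxo-3-phenylpropanoate F12.
- O-Benzylation of the enolate of F12 (BnBr, Cs2CO3, DMF), where C-alkylation is blocked by full substitution, gives 18.

**Step 10.** Hydrolysis of the hindered ester may be slow enough for hydroxide, or the C4' enolate of the ketone (which can reach C2 in a six-membered transition state), to displace the aryloxy group from the enol ether.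

The fallback uses an ester that is removed without base. It sets out from 15 and returns at 19:
- Transesterification of 15 with allyl alcohol (DMAP, toluene, reflux) gives allyl 2-(benzyloxy)-3-oxo-3-phenylpropanoate F13.
- Triflation as in step 8 gives the allyl enol triflate F14.
- Substitution with 11 as in step 9 gives the allyl ester F15.
- Pd(PPh3)4 and morpholine in THF at rt remove the allyl group and give 19.

## Further compounds

F1 | step 11 | ethyl (Z)-3-{3,5-bis(benzyloxy)-2-[(3R)-1-[4-(benzyloxy)-3-methoxyphenyl]-5-oxo-7-phenylheptan-3-yl]phenoxy}-3-phenylprop-2-enoate | CCOC(=O)/C=C(\Oc1cc(OCc2ccccc2)cc(OCc2ccccc2)c1[C@@H](CC(=O)CCc1ccccc1)CCc1ccc(OCc2ccccc2)c(OC)c1)c1ccccc1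
F2 | step 11 | (Z)-3-{3,5-bis(benzyloxy)-2-[(3R)-1-[4-(benzyloxy)-3-methoxyphenyl]-5-oxo-7-phenylheptan-3-yl]phenoxy}-3-phenylprop-2-enoic acid | OC(=O)/C=C(\Oc1cc(OCc2ccccc2)cc(OCc2ccccc2)c1[C@@H](CC(=O)CCc1ccccc1)CCc1ccc(OCc2ccccc2)c(OC)c1)c1ccccc1
F3 | step 11 | (Z)-3-{3,5-bis(benzyloxy)-2-[(3R)-1-[4-(benzyloxy)-3-methoxyphenyl]-5-oxo-7-phenylheptan-3-yl]phenoxy}-3-phenylprop-2-enoyl chloride | ClC(=O)/C=C(\Oc1cc(OCc2ccccc2)cc(OCc2ccccc2)c1[C@@H](CC(=O)CCc1ccccc1)CCc1ccc(OCc2ccccc2)c(OC)c1)c1ccccc1
F4 | step 11 | 5,7-bis(benzyloxy)-8-[(3R)-1-[4-(benzyloxy)-3-methoxyphenyl]-5-oxo-7-phenylheptan-3-yl]-2-phenyl-4H-chromen-4-one | COc1cc(CC[C@H](CC(=O)CCc2ccccc2)c2c(OCc3ccccc3)cc(OCc3ccccc3)c3c(=O)cc(-c4ccccc4)oc23)ccc1OCc1ccccc1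
F5 | step 11 | 2,3-epoxide of F4 (2,3-epoxy-2-phenylchroman-4-one core, epoxide carbons as formed) | COc1cc(CC[C@H](CC(=O)CCc2ccccc2)c2c(OCc3ccccc3)cc(OCc3ccccc3)c3C(=O)C4OC4(c5ccccc5)Oc23)ccc1OCc1ccccc1
F6 | step 11 | 5,7-bis(benzyloxy)-8-[(3R)-1-[4-(benzyloxy)-3-methoxyphenyl]-5-oxo-7-phenylheptan-3-yl]-3-hydroxy-2-phenyl-4H-chromen-4-one | COc1cc(CC[C@H](CC(=O)CCc2ccccc2)c2c(OCc3ccccc3)cc(OCc3ccccc3)c3c(=O)c(O)c(-c4ccccc4)oc23)ccc1OCc1ccccc1
F7 | step 4 | 3-[4-(benzyloxy)-3-methoxyphenyl]propanal | COc1cc(CCC=O)ccc1OCc1ccccc1
F8 | step 4 | (E)-5-[4-(benzyloxy)-3-methoxyphenyl]pent-2-enal | COc1cc(CC/C=C/C=O)ccc1OCc1ccccc1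
F9 | step 4 | (4R)-5,7-bis(benzyloxy)-4-{2-[4-(benzyloxy)-3-methoxyphenyl]ethyl}chroman-2-ol (C2 as formed) | OC1C[C@@H](CCc2ccc(OCc3ccccc3)c(OC)c2)c2c(OCc3ccccc3)cc(OCc3ccccc3)cc2O1
F10 | step 6 | methyl (E)-2-(benzyloxy)-3-{3,5-bis(benzyloxy)-2-[(3R)-1-[4-(benzyloxy)-3-methoxyphenyl]-5-[methoxy(methyl)amino]-5-oxopentan-3-yl]phenoxy}-3-phenylprop-2-enoate | COC(=O)/C(OCc1ccccc1)=C(\Oc1cc(OCc2ccccc2)cc(OCc2ccccc2)c1[C@@H](CC(=O)N(C)OC)CCc1ccc(OCc2ccccc2)c(OC)c1)c1ccccc1
F11 | step 9 | methyl 3-diazo-2-oxo-3-phenylpropanoate | COC(=O)C(=O)C(=[N+]=[N-])c1ccccc1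
F12 | step 9 | methyl 3-{3,5-bis(benzyloxy)-2-[(3R)-1-[4-(benzyloxy)-3-methoxyphenyl]-5-oxo-7-phenylheptan-3-yl]phenoxy}-2-oxo-3-phenylpropanoate (C3 as formed) | COC(=O)C(=O)C(Oc1cc(OCc2ccccc2)cc(OCc2ccccc2)c1[C@@H](CC(=O)CCc1ccccc1)CCc1ccc(OCc2ccccc2)c(OC)c1)c1ccccc1
F13 | step 10 | allyl 2-(benzyloxy)-3-oxo-3-phenylpropanoate | C=CCOC(=O)C(OCc1ccccc1)C(=O)c1ccccc1
F14 | step 10 | allyl (E)-2-(benzyloxy)-3-phenyl-3-(trifluoromethylsulfonyloxy)prop-2-enoate | C=CCOC(=O)/C(OCc1ccccc1)=C(\OS(=O)(=O)C(F)(F)F)c1ccccc1
F15 | step 10 | allyl (E)-2-(benzyloxy)-3-{3,5-bis(benzyloxy)-2-[(3R)-1-[4-(benzyloxy)-3-methoxyphenyl]-5-oxo-7-phenylheptan-3-yl]phenoxy}-3-phenylprop-2-enoate | C=CCOC(=O)/C(OCc1ccccc1)=C(\Oc1cc(OCc2ccccc2)cc(OCc2ccccc2)c1[C@@H](CC(=O)CCc1ccccc1)CCc1ccc(OCc2ccccc2)c(OC)c1)c1ccccc1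
A1 | alternative 1 | tert-butyl 3,5-bis(benzyloxy)-2-formylphenyl carbonate | CC(C)(C)OC(=O)Oc1cc(OCc2ccccc2)cc(OCc2ccccc2)c1C=O
A2 | alternative 1 | 4-phenyl-2-(trans-2-phenylcyclohexyl)oxybut-1-ene, one enantiomer, auxiliary stereochemistry not shown here or in A3 | C=C(CCc1ccccc1)OC1CCCCC1c1ccccc1
A3 | alternative 1 | 5,7-bis(benzyloxy)-4-{2-[4-(benzyloxy)-3-methoxyphenyl]ethyl}-2-(2-phenylethyl)-2-(trans-2-phenylcyclohexyl)oxychroman, C4 arranged as C5' of the target, ketal carbon undefined | COc1cc(CC[C@@H]2CC(CCc3ccccc3)(OC3CCCCC3c3ccccc3)Oc3cc(OCc4ccccc4)cc(OCc4ccccc4)c23)ccc1OCc1ccccc1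
A4 | alternative 2 | 3,5,7-tris(benzyloxy)-8-{4-[4-(benzyloxy)-3-methoxyphenyl]-1-iodobutan-2-yl}-2-phenyl-4H-chromen-4-one, C5' arranged as in the target | COc1cc(CC[C@H](CI)c2c(OCc3ccccc3)cc(OCc3ccccc3)c3c(=O)c(OCc4ccccc4)c(-c4ccccc4)oc23)ccc1OCc1ccccc1
A5 | alternative 2 | carbon monoxide | [C-]#[O+]
A6 | alternative 2 | 9-(2-phenylethyl)-9-borabicyclo[3.3.1]nonane | C(Cc1ccccc1)B1C2CCCC1CCC2
A7 | alternative 2 | 3,5,7-tris(benzyloxy)-8-[(3R)-1-[4-(benzyloxy)-3-methoxyphenyl]-5-oxo-7-phenylheptan-3-yl]-2-phenyl-4H-chromen-4-one (identical with 21) | COc1cc(CC[C@H](CC(=O)CCc2ccccc2)c2c(OCc3ccccc3)cc(OCc3ccccc3)c3c(=O)c(OCc4ccccc4)c(-c4ccccc4)oc23)ccc1OCc1ccccc1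
A8 | alternative 3 | 3,5-bis(benzyloxy)-2-{4-[4-(benzyloxy)-3-methoxyphenyl]-1-[2-(2-phenylethyl)-1,3-dioxolan-2-yl]butan-2-yl}-6-(trimethylsilyl)phenyl trifluoromethanesulfonate, C5' arranged as in the target | COc1cc(CC[C@H](CC2(CCc3ccccc3)OCCO2)c2c(OCc3ccccc3)cc(OCc3ccccc3)c([Si](C)(C)C)c2OS(=O)(=O)C(F)(F)F)ccc1OCc1ccccc1
A9 | alternative 3 | 3-phenylpropiolic acid | OC(=O)C#Cc1ccccc1
A10 | alternative 3 | 5,7-bis(benzyloxy)-8-{4-[4-(benzyloxy)-3-methoxyphenyl]-1-[2-(2-phenylethyl)-1,3-dioxolan-2-yl]butan-2-yl}-2-phenyl-4H-chromen-4-one, C5' arranged as in the target | COc1cc(CC[C@H](CC2(CCc3ccccc3)OCCO2)c2c(OCc3ccccc3)cc(OCc3ccccc3)c3c(=O)cc(-c4ccccc4)oc23)ccc1OCc1ccccc1
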